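**Minutes, meeting on Sunday's flask.** The chair asked what stays put between Sunday's and Saturday's flasks at one solid substrate charge, and the kineticist proposed working with the fraction left and not the fraction made.

common to all: solid substrate 0.10 M
- Sunday's: reagent 0.13 M; the very flask that is asked about, followed so far
- Saturday's: reagent 0.26 M; run made earlier
- flask: reagent 0.130 M; time 6.0 min

| Sunday's: time / s | Sunday's: target / % | Saturday's: time / min | Saturday's: target / % |
|---|---|---|---|
| 10.0 | 2 | 0.333 | 8 |
| 25.0 | 9 | 0.667 | 21 |
| 50.0 | 19 | 1.33 | 38 |
| 80.0 | 27 | 2.00 | 45 |
| 120 | 30 | 4.00 | 55 |

(standard deviation of a reading: 2 percentage points)

- solid, in amounts per volume of the solution: solid substrate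
- at the start none of the solid substrate is in solution

1. target at 6.0 min, in percent of the solid substrate charged
2. the change that raises the amount of target at 6.0 min, in percent of the solid substrate charged most ("none" if none brings more than 2 percentage points) (delta / eta / beta / none)
3. amount of target at 6.0 min, in percent of the solid substrate charged, after eta

- delta: doubling the amount of reagent, all else as stated
- eta: doubling the dissolution coefficient of the solid substrate, all else as stated
- beta: doubling the solubility of the solid substrate, all else as stated

The kineticist defined the miss number as the natural logarithm of one over the fraction of the charge not found as target, divided by the equivalents of reagent charged, [reagent]/[solid substrate]. Saturday's last reading of 55% gives 0.307, with the scatter of that reading in it. Sunday's last reading gives 0.274, lower, and that flask was still rising, from 27% to 30%.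

Carrying Saturday's number to Sunday's flask, the kineticist reckoned 32.9% at 6.0 min. Doubling the reagent gives Saturday's recipe, whose 55% is higher than that reckoning, so the kineticist's choice was delta. The miss number holds no term for dissolution, so eta was left to the forecaster.

The forecaster gave 32%, delta and 33% after eta, reading the levelling as follows: “That looks like the reagent running out”.

    dissolved substrate + target → side product A (k = 1.87 M⁻¹ s⁻¹)
    dissolved substrate + reagent → target (k = 1.05 M⁻¹ s⁻¹)
    solid substrate ⇌ dissolved substrate, rate k3*(cs3 - [dissolved substrate]) while solid is left; crystals form when [dissolved substrate] > cs3 (solubility = 24.0 mM, k = 0.0290 s⁻¹)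
    solid substrate + target → side product B (k = 0.0186 M⁻¹ s⁻¹)

Sunday's flask gives 33.6%, with delta best at 20 percentage points and 34.1% after eta. Its miss number is 0.315, close to 0.307. The flask has come to rest: target reads 33.6% at 6.00 min and 33.6% at 60.0 min, and side product A reads 61.2% and 61.2%. At rest, solid substrate, the limiting reagent here, stands at 0%, while 49% of the reagent remains. A run that finds that reagent still there tells against the forecast's reading of the levelling, though not against its 32%.

With 0.040 M of solid substrate, 3.25 equivalents and 0.307 give 63.1%. The computed flask gives 62.4%.

Readings and results were computed for an exercise, and the scatter is random.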